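## Retrosynthetic overview
1. The target is a 7,7′-dihydroxy-6,6′,8,8′-tetramethoxy-4,4′-bicoumarin. It comes from selective cleavage of the two central (C7) aryl methyl ethers of the hexamethoxy-4,4′-bicoumarin.
2. The hexamethoxy biscoumarin comes from Ni(0)-mediated reductive (Ullmann-type) homocoupling of two molecules of 6,7,8-trimethoxycoumarin-4-yl tosylate, which forms the C4–C4′ bond.
3. The tosylate comes from 4-hydroxy-6,7,8-trimethoxycoumarin, which is built from 2,3,4-trimethoxyphenol and Meldrum's acid (aryl malonate half-ester, then Friedel–Crafts/Eaton cyclisation).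
4. Ring order: the pyranone ring is formed first (steps 1–2), then the biaryl bond (step 4), and the C7 phenols are unmasked last (step 5).

**Assumption:** the target SMILES has no stereocentres and no defined axial chirality. The C4–C4′ axis carries only H ortho and peri substituents, as in 1,1′-binaphthyl, so it is not configurationally stable. No stereocentre needs to be set. Catalysts and bulk reagents appear only in the conditions and are not numbered.

## Route

**Step 1**
Reactants: 1 (2,3,4-trimethoxyphenol); 2 (Meldrum's acid)
Product: 3 (3-oxo-3-(2,3,4-trimethoxyphenoxy)propanoic acid)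
Conditions: neat, 90–110 °C, 3 h (acetone distils off)
Reagents that add atoms: Meldrum's acid, CC1(C)OC(=O)CC(=O)O1 (supplies the malonyl unit, C3H2O3 after loss of acetone)
Why: heating Meldrum's acid expels acetone to give a carboxyketene, which the phenol traps to form the aryl malonate half-ester (ketene acylation of a phenol). No stereocentre is formed.

**Step 2**
Reactant: 3
Product: 4 (4-hydroxy-6,7,8-trimethoxycoumarin)
Conditions: Eaton's reagent (P2O5/MsOH), 70 °C, 1–2 h
Reagents that add atoms: none (net loss of H2O)
Why: the acid gives an acylium ion that acylates the only free carbon ortho to the aryloxy group (C6 of the phenol). That carbon is para to the 3-OMe and so is activated. The resulting β-keto lactone enolises to the 4-hydroxycoumarin (intramolecular Friedel–Crafts acylation).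

**Step 3**
Reactants: 4; 5 (p-toluenesulfonyl chloride)
Product: 6 (6,7,8-trimethoxy-2-oxo-2H-chromen-4-yl 4-methylbenzenesulfonate)
Conditions: TsCl, Et3N, cat. DMAP, CH2Cl2, 0 °C to rt
Reagents that add atoms: TsCl, Cc1ccc(cc1)S(=O)(=O)Cl (adds the Ts group)
Why: the acidic 4-OH (vinylogous acid) is O-sulfonylated to give a stable vinyl tosylate that can add oxidatively to Ni(0) (O-sulfonylation).

**Step 4**
Reactants: 6 (two molecules, 2 equiv)
Product: 7 (6,6′,7,7′,8,8′-hexamethoxy-4,4′-bi(2H-chromene)-2,2′-dione), formed by 2 × 6 → 7 + 2 "TsO–Zn" salt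
Conditions: NiCl2(PPh3)2 (10 mol%), PPh3 (40 mol%), Zn dust (excess), Et4NI, DMF, 60 °C
Reagents that add atoms: none (both tosylate groups leave as zinc tosylate; Zn is the terminal reductant)
Why: Zn reduces Ni(II) to Ni(0), which inserts into the electron-poor C4–OTs bond. Two Ar–Ni species then couple by reductive elimination (Ni-mediated Ullmann-type homocoupling). Atom balance: 2 × C19H18O8S − 2 TsO (C7H7O3S) = C24H22O10, which is compound 7. The lactone, the OMe groups and the C3=C4 alkene survive, and no stereocentre is formed.

**Step 5**
Reactant: 7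
Product: 8 (target)
Conditions: BCl3 (4–6 equiv), CH2Cl2, −78 °C to 0 °C, 3 h; then MeOH quench
Reagents that add atoms: none (two CH2 units are lost as MeCl/B(OMe)3)
Why: the C7 OMe of each 6,7,8-trimethoxy array is flanked by two OMe groups, so it is the most hindered and the best chelated to boron. It is also para to C4a, which is conjugated to the C3=C4–C2=O acceptor. BCl3 therefore cleaves these two methyl ethers selectively (Lewis-acid aryl methyl ether cleavage), giving the free 7-OH groups of the target, C22H18O10.

## Compound list
1 | 2,3,4-trimethoxyphenol | Oc1ccc(OC)c(OC)c1OC | starting material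
2 | Meldrum's acid | CC1(C)OC(=O)CC(=O)O1 | starting material
3 | 3-oxo-3-(2,3,4-trimethoxyphenoxy)propanoic acid | OC(=O)CC(=O)Oc1ccc(OC)c(OC)c1OC | intermediate
4 | 4-hydroxy-6,7,8-trimethoxycoumarin | COc1cc2c(O)cc(=O)oc2c(OC)c1OC | intermediate
5 | p-toluenesulfonyl chloride | Cc1ccc(cc1)S(=O)(=O)Cl | starting material
6 | 6,7,8-trimethoxy-2-oxo-2H-chromen-4-yl tosylate | COc1cc2c(OS(=O)(=O)c3ccc(C)cc3)cc(=O)oc2c(OC)c1OC | intermediate
7 | 6,6′,7,7′,8,8′-hexamethoxy-4,4′-bicoumarin | COc1cc2c(-c3cc(=O)oc4c(OC)c(OC)c(OC)cc34)cc(=O)oc2c(OC)c1OC | intermediate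
8 | 7,7′-dihydroxy-6,6′,8,8′-tetramethoxy-4,4′-bicoumarin (no stereocentres) | COc1cc2c(-c3cc(=O)oc4c(OC)c(O)c(OC)cc34)cc(=O)oc2c(OC)c1O | target

**Total steps:** 5. **Longest linear sequence:** 5 (1 → 3 → 4 → 6 → 7 → 8).

## Three steps most likely to fail
1. **Step 5, regioselective bis-demethylation.** BCl3 may also cleave the 6-OMe or 8-OMe groups, or stall at the mono-phenol.
   - Fallback: change the order. Demethylate the C7-OMe selectively at the monomer stage (tosylate 6, AlCl3 or MgI2) and protect the 7-OH as its MOM ether. Then run the Ni homocoupling and remove the MOM groups with HCl/MeOH, so no late-stage selectivity is needed.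
2. **Step 4, Ni homocoupling.** Hydrodetosylation to 6,7,8-trimethoxycoumarin, or reduction of the C3=C4 alkene, may compete with coupling.
   - Fallback: convert 4 to the 4-chlorocoumarin with POCl3 and use a Cu-mediated Ullmann coupling. Alternatively, make the 4-boronate from tosylate 6 by Pd-catalysed Miyaura borylation and couple it by Pd/Cu oxidative homocoupling.
3. **Step 2, Eaton cyclisation.** The strong acid may demethylate the crowded central OMe, or conversion of the half-ester may be poor.
   - Fallback: acylate phenol 1 with AcOH/BF3·OEt2 to give the 2′-hydroxy-3′,4′,5′-trimethoxyacetophenone. Then treat it with NaH and diethyl carbonate to close the ring and give 4.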